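## Retrosynthetic overview

1. Target ⇒ a C1,C3-dibenzoyl bicyclic trione: the last step exchanges the C3 benzoyl for prenyl (Tsuji–Trost C-prenylation, then retro-Claisen).
2. Key disconnection C1–C8, the bond the biosynthesis closes: cation–enol cyclisation of a C2v-symmetric 4,4-dialkyl-2,6-dibenzoyl dienone. Its quaternary carbon is not a stereocentre, so the C7 stereocentre of the ionising arm alone fixes C1 and C5, and only benzoyl-bearing carbons can be attacked (type A connectivity enforced).
3. The quaternary carbon ⇒ two C-alkylations of 2,4-dibenzoylphloroglucinol: (R)-lavandulyl triflate (pendant arm), then an (S)-lavandulol-derived tertiary-methoxy triflate (cation precursor).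
4. Both arms ⇒ racemic lavandulol (two lipase resolutions); dibenzoylphloroglucinol ⇒ phloroglucinol + benzoyl chloride.
5. Ring order: the phloroglucinol ring is bought and dearomatised; the only ring made is the C5–C6–C7–C8–C1–C9 cyclohexanone, which closes the bicyclo[3.3.1]nonane in one step.

Numbering of the bicycle: C1 benzoyl bridgehead, C2–C4 enolised diketone, C5 second bridgehead, C6–C8 saturated bridge, C9 bridging ketone.

Assumption: porcine pancreatic lipase acylates (S)-lavandulol faster and Candida antarctica lipase B acylates (R)-lavandulol faster; if a batch shows the opposite sense, the two enzymes exchange roles and nothing else changes.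

## Route

Step 1
Reactants: 1 (±)-lavandulol
Product: 2 (R)-lavandulol [(2R)-5-methyl-2-(prop-1-en-2-yl)hex-4-en-1-ol]
Conditions: porcine pancreatic lipase, succinic anhydride (0.7 equiv), t-BuOMe, 25 °C, to ca. 60% conversion; aq. NaHCO3 wash
Reagents that add atoms: none
Why: Lipase-catalysed kinetic resolution (enantioselective acylation): the (S)-alcohol is esterified faster, so past 50% conversion the unreacted (R)-alcohol remains in high ee and the acid ester is washed out; this centre becomes the side-chain stereocentre of the target.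

Step 2
Reactants: 2 (R)-lavandulol
Product: 3 (2R)-5-methyl-2-(prop-1-en-2-yl)hex-4-en-1-yl trifluoromethanesulfonate
Conditions: Tf2O, 2,6-lutidine, CH2Cl2, −78 °C; short silica plug, used at once
Reagents that add atoms: trifluoromethanesulfonic anhydride, O=S(=O)(OS(=O)(=O)C(F)(F)F)C(F)(F)F
Why: O-sulfonylation of a primary alcohol, stereocentre untouched; the triflate is needed because this β-branched, non-allylic carbon is a poor SN2 electrophile as a halide.

Step 3
Reactants: 1 (±)-lavandulol
Product: 4 (S)-lavandulol [(2S)-5-methyl-2-(prop-1-en-2-yl)hex-4-en-1-ol]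
Conditions: Candida antarctica lipase B (immobilised), vinyl acetate, hexane, 25 °C, to ca. 75% conversion; chromatography
Reagents that add atoms: none
Why: Lipase-catalysed kinetic resolution (irreversible transesterification) with the opposite enantiopreference: the (R)-alcohol is acetylated, and pushing conversion well past 50% leaves the (S)-alcohol in high ee; this centre becomes C7 of the target.

Step 4
Reactants: 4 (S)-lavandulol
Product: 5 (2R)-2-(2-methoxypropan-2-yl)-5-methylhex-4-en-1-ol
Conditions: [N,N′-bis(3,5-di-tert-butylsalicylidene)-1,2-cyclohexanediaminato]cobalt (divalent cobalt, C36H52CoN2O2, 3 mol %), N-fluoro-2,4,6-trimethylpyridinium triflate, PhSiH3, MeOH/PhCF3, 0 °C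
Reagents that add atoms: methanol, CO
Why: Cobalt-hydride hydrogen-atom-transfer Markovnikov hydroalkoxylation (Mukaiyama-type radical–polar crossover): the 1,1-disubstituted isopropenyl group takes up the hydrogen atom faster than the trisubstituted prenyl alkene and methanol traps the tertiary cation equivalent; the stereocentre is untouched (S becomes R only through CIP priorities).

Step 5
Reactants: 5 (2R)-2-(2-methoxypropan-2-yl)-5-methylhex-4-en-1-ol
Product: 6 (2R)-2-(2-methoxypropan-2-yl)-5-methylhex-4-en-1-yl trifluoromethanesulfonate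
Conditions: Tf2O, 2,6-lutidine, CH2Cl2, −78 °C; short silica plug, used at once
Reagents that add atoms: trifluoromethanesulfonic anhydride, O=S(=O)(OS(=O)(=O)C(F)(F)F)C(F)(F)F
Why: O-sulfonylation of the primary alcohol; the tertiary methyl ether is inert here and is kept as the latent C8 cation.

Step 6
Reactants: 7 phloroglucinol; 8 benzoyl chloride (2.2 equiv)
Product: 9 2,4-dibenzoylphloroglucinol [(2,4,6-trihydroxy-1,3-phenylene)bis(phenylmethanone)]
Conditions: AlCl3 (4 equiv), PhNO2, 80 °C; aq. HCl
Reagents that add atoms: none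
Why: Double Friedel–Crafts acylation; the doubly deactivated ring does not take a third acyl group, leaving one free ring carbon and a C2v-symmetric substitution pattern.

Step 7
Reactants: 9 2,4-dibenzoylphloroglucinol; 3 (R)-lavandulyl triflate
Product: 10 {2,4,6-trihydroxy-5-[(2S)-5-methyl-2-(prop-1-en-2-yl)hex-4-en-1-yl]-1,3-phenylene}bis(phenylmethanone)
Conditions: LiN(SiMe3)2 (3 equiv), THF/toluene, 0 °C; then 3 (1.0 equiv), 0 → 23 °C; aq. NH4Cl
Reagents that add atoms: none
Why: SN2 C-alkylation of a lithium phenoxide at the only unsubstituted ring carbon; lithium chelation between phenoxide and benzoyl oxygens in a weakly polar medium disfavours O-alkylation, and the side-chain stereocentre is β to the reacting carbon and untouched.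

Step 8
Reactants: 10 lavandulyl-dibenzoylphloroglucinol; 6 methoxy triflate
Product: 11 2,6-dibenzoyl-3,5-dihydroxy-4-[(2R)-2-(2-methoxypropan-2-yl)-5-methylhex-4-en-1-yl]-4-[(2S)-5-methyl-2-(prop-1-en-2-yl)hex-4-en-1-yl]cyclohexa-2,5-dien-1-one
Conditions: LiN(SiMe3)2 (3 equiv), THF/toluene, 0 °C; then 6 (1.3 equiv), 0 → 23 °C; aq. NH4Cl
Reagents that add atoms: none
Why: Alkylative dearomatisation (SN2 C-alkylation at the already substituted carbon, the only ring carbon without an acyl group) gives the gem-dialkyl dienone; its quaternary carbon is not a stereocentre because the two ring branches are identical, so no diastereomers arise.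

Step 9
Reactants: 11 gem-dialkyl dibenzoyl dienone
Product: 15 (1R,5S,7R)-1,3-dibenzoyl-2-hydroxy-8,8-dimethyl-7-(3-methylbut-2-en-1-yl)-5-[(2S)-5-methyl-2-(prop-1-en-2-yl)hex-4-en-1-yl]bicyclo[3.3.1]non-2-ene-4,9-dione, via bis-silyl dienol ether 12 (not isolated), via tertiary carbocation 13 (not isolated), via silyl enol ether 14 (not isolated)
Conditions: Me3SiOTf (3.5 equiv), 2,6-di-tert-butyl-4-methylpyridine (3 equiv), CH2Cl2, −78 → 0 °C; then 1 M HCl/THF
Reagents that add atoms: none
Why: Proposed new method: Me3SiOTf silylates both enols and ionises the tertiary methyl ether (as in silyl-triflate cleavage of tert-alkyl ethers), and the C8 cation is captured by one of the two equivalent benzoyl-bearing enol carbons through the chair transition state with the C7 prenyl equatorial (exo), so the one pre-set stereocentre fixes C1 and C5 and only type A connectivity can form; the hindered pyridine traps protons so the isopropenyl and prenyl groups are never protonated, O-alkyl isomers can re-ionise, and the closest known reaction types are the Lewis-acid-mediated tert-alkylation of silyl enol ethers (Reetz alkylation) and the cation–enol cyclisations of dearomatised acylphloroglucinols that mirror the biosynthetic ring closure.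

Step 10
Reactants: 15 C1,C3-dibenzoyl bicycle; 16 prenyl acetate (1.05 equiv)
Product: 18 (1R,5S,7R)-1-benzoyl-2-hydroxy-8,8-dimethyl-3,7-bis(3-methylbut-2-en-1-yl)-5-[(2S)-5-methyl-2-(prop-1-en-2-yl)hex-4-en-1-yl]bicyclo[3.3.1]non-2-ene-4,9-dione, via C3-prenylated tetraketone 17 (not isolated)
Conditions: Pd(PPh3)4 (5 mol %), THF, 40 °C; then K2CO3 (2 equiv), MeOH, 0 °C; aq. HCl
Reagents that add atoms: none
Why: Proposed new method: Tsuji–Trost C-prenylation of the acidic 2-benzoyl-1,3-dione (O-prenyl isomers re-ionise on zerovalent palladium and funnel to carbon at the less hindered allyl terminus) gives the non-enolisable C3-quaternary ketone 17, and methoxide then removes only the C3 benzoyl by retro-Claisen cleavage because that releases a planar β-diketone enolate whereas loss of the bridgehead C1 benzoyl would need an anti-Bredt enolate; closest known reaction types are palladium-catalysed allylation of 2-substituted 1,3-diones and deacylative (retro-Claisen) allylation.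

## Compound list

1 | (±)-lavandulol, racemic 5-methyl-2-(prop-1-en-2-yl)hex-4-en-1-ol | CC(C)=CCC(CO)C(C)=C | starting material
2 | (R)-lavandulol | C=C(C)[C@@H](CC=C(C)C)CO | intermediate
3 | (2R)-5-methyl-2-(prop-1-en-2-yl)hex-4-en-1-yl triflate | C=C(C)[C@@H](CC=C(C)C)COS(=O)(=O)C(F)(F)F | intermediate
4 | (S)-lavandulol | C=C(C)[C@H](CC=C(C)C)CO | intermediate
5 | (2R)-2-(2-methoxypropan-2-yl)-5-methylhex-4-en-1-ol | COC(C)(C)[C@H](CC=C(C)C)CO | intermediate
6 | (2R)-2-(2-methoxypropan-2-yl)-5-methylhex-4-en-1-yl triflate | COC(C)(C)[C@H](CC=C(C)C)COS(=O)(=O)C(F)(F)F | intermediate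
7 | phloroglucinol | Oc1cc(O)cc(O)c1 | starting material
8 | benzoyl chloride | O=C(Cl)c1ccccc1 | starting material
9 | 2,4-dibenzoylphloroglucinol | Oc1cc(O)c(C(=O)c2ccccc2)c(O)c1C(=O)c1ccccc1 | intermediate
10 | {2,4,6-trihydroxy-5-[(2S)-5-methyl-2-(prop-1-en-2-yl)hex-4-en-1-yl]-1,3-phenylene}bis(phenylmethanone) | C=C(C)[C@@H](CC=C(C)C)Cc1c(O)c(C(=O)c2ccccc2)c(O)c(C(=O)c2ccccc2)c1O | intermediate
11 | 2,6-dibenzoyl-3,5-dihydroxy-4-[(2R)-2-(2-methoxypropan-2-yl)-5-methylhex-4-en-1-yl]-4-[(2S)-5-methyl-2-(prop-1-en-2-yl)hex-4-en-1-yl]cyclohexa-2,5-dien-1-one | C=C(C)[C@@H](CC=C(C)C)CC1(C[C@@H](CC=C(C)C)C(C)(C)OC)C(O)=C(C(=O)c2ccccc2)C(=O)C(C(=O)c2ccccc2)=C1O | intermediate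
12 | 3,5-bis(trimethylsilyloxy) analogue of 11 (bis-silyl dienol ether; one of several equilibrating silyl tautomers) | C=C(C)[C@@H](CC=C(C)C)CC1(C[C@@H](CC=C(C)C)C(C)(C)OC)C(O[Si](C)(C)C)=C(C(=O)c2ccccc2)C(=O)C(C(=O)c2ccccc2)=C1O[Si](C)(C)C | intermediate (not isolated)
13 | tertiary carbocation formed from 12 by loss of methoxide at the CMe2 carbon, configuration of the adjacent CH unchanged | C=C(C)[C@@H](CC=C(C)C)CC1(C[C@@H](CC=C(C)C)[C+](C)C)C(O[Si](C)(C)C)=C(C(=O)c2ccccc2)C(=O)C(C(=O)c2ccccc2)=C1O[Si](C)(C)C | intermediate (not isolated)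
14 | (1R,5S,7R)-1,3-dibenzoyl-8,8-dimethyl-7-(3-methylbut-2-en-1-yl)-5-[(2S)-5-methyl-2-(prop-1-en-2-yl)hex-4-en-1-yl]-4-(trimethylsilyloxy)bicyclo[3.3.1]non-3-ene-2,9-dione | C=C(C)[C@@H](CC=C(C)C)C[C@@]12C[C@@H](CC=C(C)C)C(C)(C)[C@@](C(=O)c3ccccc3)(C1=O)C(=O)C(C(=O)c3ccccc3)=C2O[Si](C)(C)C | intermediate (not isolated)
15 | (1R,5S,7R)-1,3-dibenzoyl-2-hydroxy-8,8-dimethyl-7-(3-methylbut-2-en-1-yl)-5-[(2S)-5-methyl-2-(prop-1-en-2-yl)hex-4-en-1-yl]bicyclo[3.3.1]non-2-ene-4,9-dione | C=C(C)[C@@H](CC=C(C)C)C[C@@]12C[C@@H](CC=C(C)C)C(C)(C)[C@@](C(=O)c3ccccc3)(C1=O)C(O)=C(C(=O)c3ccccc3)C2=O | intermediate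
16 | prenyl acetate (3-methylbut-2-en-1-yl acetate) | CC(C)=CCOC(C)=O | starting material
17 | (1R,5S,7R)-1,3-dibenzoyl-8,8-dimethyl-3,7-bis(3-methylbut-2-en-1-yl)-5-[(2S)-5-methyl-2-(prop-1-en-2-yl)hex-4-en-1-yl]bicyclo[3.3.1]nonane-2,4,9-trione, mixture of C3 epimers | C=C(C)[C@@H](CC=C(C)C)C[C@@]12C[C@@H](CC=C(C)C)C(C)(C)[C@@](C(=O)c3ccccc3)(C1=O)C(=O)C(CC=C(C)C)(C(=O)c3ccccc3)C2=O | intermediate (not isolated)
18 | (1R,5S,7R)-1-benzoyl-2-hydroxy-8,8-dimethyl-3,7-bis(3-methylbut-2-en-1-yl)-5-[(2S)-5-methyl-2-(prop-1-en-2-yl)hex-4-en-1-yl]bicyclo[3.3.1]non-2-ene-4,9-dione | C=C(C)[C@@H](CC=C(C)C)C[C@@]12C[C@@H](CC=C(C)C)C(C)(C)[C@@](C(=O)c3ccccc3)(C1=O)C(O)=C(CC=C(C)C)C2=O | target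

## Step count and risks

Total step count: 10.
Longest linear sequence: 6 steps (1, 2, 7, 8, 9, 10 or 3, 4, 5, 8, 9, 10).

Three steps most likely to fail:

Step 9 (key cyclisation). The C–C closure joins two quaternary carbons at an acyl-bearing enol carbon and competes with O-cyclisation, elimination and a 1,2-hydride shift of the cation. The fallback blocks the flanking oxygens. It sets out from 11: O-methylation with Me3SiCHN2 in MeOH/toluene gives, after separation from regioisomeric ethers, the symmetric dimethyl ether 2,6-dibenzoyl-3,5-dimethoxy-4,4-dialkylcyclohexa-2,5-dien-1-one F1, in which only the benzoyl-bearing carbons can capture the cation. The same Me3SiOTf ionisation then gives the C4 methyl enol ether of the bicycle F2, the intermediate oxocarbenium ion losing its methyl group to triflate. LiCl in DMSO at 120 °C cleaves the remaining methyl ether and the route is rejoined at 15.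

Step 8 (quaternary carbon by SN2 with a hindered triflate). O-alkylation or no reaction may win because the electrophile carries a fully substituted carbon next to its β-carbon. The fallback reverses the order of the two alkylations. It sets out from 9: aromatic C-alkylation with 6 (LiN(SiMe3)2, THF/toluene), where no quaternary carbon is formed, gives the mono-alkylated 5-[(2R)-2-(2-methoxypropan-2-yl)-5-methylhex-4-en-1-yl]-2,4-dibenzoylphloroglucinol F3. The dearomatising alkylation is then done with the less hindered lavandulyl triflate 3, and the route is rejoined at 11.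

Step 10 (benzoyl-for-prenyl exchange). The C-prenylation at the acyl-bearing carbon may stall at O-prenyl isomers, or the product enolate may be prenylated again. The fallback separates deacylation from prenylation. It sets out from 15: N-iodosuccinimide with K2CO3 in MeOH at 0 °C iodinates C3 and methanolysis of the resulting non-enolisable ketone removes the benzoyl group, giving the 3-iodo enol 1-benzoyl-2-hydroxy-3-iodo bicyclic dione F4. Zinc dust in acetic acid reduces it to the C3-unsubstituted 1-benzoyl bicyclic trione F5. This is C-prenylated with 16 and Pd(PPh3)4 in THF (Tsuji–Trost allylation of a cyclic 1,3-dione), and the route is rejoined at 18.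

## Further compounds

F1 | step 9 | 2,6-dibenzoyl-3,5-dimethoxy-4-[(2R)-2-(2-methoxypropan-2-yl)-5-methylhex-4-en-1-yl]-4-[(2S)-5-methyl-2-(prop-1-en-2-yl)hex-4-en-1-yl]cyclohexa-2,5-dien-1-one | C=C(C)[C@@H](CC=C(C)C)CC1(C[C@@H](CC=C(C)C)C(C)(C)OC)C(OC)=C(C(=O)c2ccccc2)C(=O)C(C(=O)c2ccccc2)=C1OC
F2 | step 9 | (1R,5S,7R)-1,3-dibenzoyl-4-methoxy-8,8-dimethyl-7-(3-methylbut-2-en-1-yl)-5-[(2S)-5-methyl-2-(prop-1-en-2-yl)hex-4-en-1-yl]bicyclo[3.3.1]non-3-ene-2,9-dione | C=C(C)[C@@H](CC=C(C)C)C[C@@]12C[C@@H](CC=C(C)C)C(C)(C)[C@@](C(=O)c3ccccc3)(C1=O)C(=O)C(C(=O)c3ccccc3)=C2OC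
F3 | step 8 | {2,4,6-trihydroxy-5-[(2R)-2-(2-methoxypropan-2-yl)-5-methylhex-4-en-1-yl]-1,3-phenylene}bis(phenylmethanone) | COC(C)(C)[C@H](CC=C(C)C)Cc1c(O)c(C(=O)c2ccccc2)c(O)c(C(=O)c2ccccc2)c1O
F4 | step 10 | (1R,5R,7R)-1-benzoyl-2-hydroxy-3-iodo-8,8-dimethyl-7-(3-methylbut-2-en-1-yl)-5-[(2S)-5-methyl-2-(prop-1-en-2-yl)hex-4-en-1-yl]bicyclo[3.3.1]non-2-ene-4,9-dione (same spatial arrangement as 15) | C=C(C)[C@@H](CC=C(C)C)C[C@@]12C[C@@H](CC=C(C)C)C(C)(C)[C@@](C(=O)c3ccccc3)(C1=O)C(O)=C(I)C2=O
F5 | step 10 | (1R,5S,7R)-1-benzoyl-2-hydroxy-8,8-dimethyl-7-(3-methylbut-2-en-1-yl)-5-[(2S)-5-methyl-2-(prop-1-en-2-yl)hex-4-en-1-yl]bicyclo[3.3.1]non-2-ene-4,9-dione | C=C(C)[C@@H](CC=C(C)C)C[C@@]12C[C@@H](CC=C(C)C)C(C)(C)[C@@](C(=O)c3ccccc3)(C1=O)C(O)=CC2=O
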